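**Plan**

- Numbering: ring C1 (CH–O‑angelate), C2 (CH2), C3/C4 (epoxide, CH3 on C4), C5 (OAc), C6 (O‑senecioate), C7 (isopropenyl, whose central carbon is C11), C8 (CH2), C9 (OAc), C10 (C(CH3)OH).
- Enabling feature: C2 and C7 are 1,6‑related and C7 carries the only exocyclic carbon. Tying C11 to C2 as a one‑carbon ketone bridge turns the ten‑membered ring into a bicyclo[4.4.1]undecanone, which is a tropone–diene adduct.
- Retrosynthetic cuts, in order: the four ester C–O bonds and the epoxide; C11=CH2; the C2–C11 bond is restored next to a C1 ketone (reverse of a retro‑aldol); finally C7–C8 and C1–C2 ([6+4]).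
- Forward: the [6+4] closes the ten‑membered ring as a rigid bicycle; both faces are oxygenated there; C11 receives its methyl; a C1 ketone triggers retro‑aldol opening to the monocycle; isopropenyl, esters and epoxide follow.
- Stereochemistry: C7 from the cycloaddition (single enantiomer by lipase acetylation at C9); C5, C6 and C10 by osmylation of the exposed faces of the bicycle; C9 and C1 by hydride delivery from the C10 hydroxyl; C3/C4 by epoxidation directed by the C5 hydroxyl.

Key step: step 5

Assumption: up to compound 13 the bicycle reacts in the conformation born in the exo transition state, with C9=C10 lying over the C11 carbonyl and the C1 silyloxy group pointing outward.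
Remark: compounds 9 to 15 are racemic and are drawn as the enantiomer that is carried on.

**Step 1**
Reactants: 1 4-methylanisole
Product: 2 1-methoxy-4-methylcyclohexa-1,4-diene
Conditions: Li, NH3 (l), t-BuOH, THF, −78 to −33 °C; NH4Cl
Reagents that add atoms: none
Why: Birch reduction of an anisole should give the 2,5-dihydro product with the methoxy and methyl groups on the two remaining double bonds; no stereocentre is formed.

**Step 2**
Reactants: 2 1-methoxy-4-methylcyclohexa-1,4-diene; 3 bromoform
Product: 4 7,7-dibromo-1-methoxy-4-methylbicyclo[4.1.0]hept-3-ene (racemic)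
Conditions: KOC(CH3)3, pentane, −10 to 0 °C
Reagents that add atoms: none
Why: Dibromocarbene [2+1] cycloaddition; the electrophilic carbene should pick the enol ether double bond over the alkyl-substituted one, and the cis ring fusion is the only one possible.

**Step 3**
Reactants: 4 7,7-dibromo-1-methoxy-4-methylbicyclo[4.1.0]hept-3-ene
Product: 6 4-methyltropone, via 2-bromo-5-methylcyclohepta-2,5-dien-1-one 5 (not isolated)
Conditions: AgNO3, acetone–H2O, 50 °C; then Et3N
Reagents that add atoms: water (O)
Why: Silver-assisted electrocyclic opening of the gem-dibromocyclopropane (cyclopropyl to allyl cation, stabilised by methoxy, then hydrolysis) followed by base-induced loss of HBr should give the tropone, as in the known anisole-to-tropone ring expansion.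

**Step 4**
Reactants: 7 (E)-2-methylbut-2-enal
Product: 8 (E)-1-(tert-butyldimethylsilyloxy)-2-methylbuta-1,3-diene
Conditions: TBSOTf, Et3N, Et2O, 0 °C to rt
Reagents that add atoms: tert-butyldimethylsilyl triflate (CC(C)(C)[Si](C)(C)OS(=O)(=O)C(F)(F)F)
Why: Silyl dienol ether formation by γ-deprotonation of the O-silylated enal; the s-trans enal should give the E enol ether.

**Step 5**
Reactants: 6 4-methyltropone; 8 (E)-1-(tert-butyldimethylsilyloxy)-2-methylbuta-1,3-diene
Product: 9 racemic exo [6+4] adduct (bicyclo[4.4.1]undecatrienone: C11 ketone bridging C2 and C7; C1 OTBS; C3=C4(CH3)–C5=C6; C9=C10(CH3))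
Conditions: toluene, BHT (cat.), 110 °C, sealed tube
Reagents that add atoms: none
Why: Thermal concerted π6s+π4s cycloaddition of the tropone triene (C2 to C7) with the s-cis diene; the closest known reaction type is the exo-selective [6+4] addition of tropone to 1-oxygenated butadienes. Both σ bonds (C7–C8 and C1–C2) form in one suprafacial–suprafacial event, which closes the ten-membered carbocycle and with it the two seven-membered rings of the bicyclo[4.4.1] frame, C11 remaining as the ketone bridge. C2 and C7 are set cis by suprafacial bonding on the tropone, and C1 follows from the E enol ether geometry in the exo transition state (diene under the carbonyl), which leaves the silyloxy group outward. The step needs [6+4] over [4+2] periselectivity and exo topology, both inherent to tropone with acyclic electron-rich dienes because the interior carbons of diene and triene meet out of phase in the endo arrangement. The orientation of the unsymmetrical tropone is not steered by the remote methyl, so the isomer with methyl on C4 has to be separated from the one with methyl on C5. The adduct is racemic; the absolute configuration is fixed in step 12.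

**Step 6**
Reactants: 9 racemic exo [6+4] adduct
Product: 10 5,6-cis-diol of 9 (both hydroxyls on the face turned away from the C8–C1 bridge)
Conditions: OsO4 (cat.), NMO, acetone–H2O, 0 °C
Reagents that add atoms: N-methylmorpholine N-oxide (C[N+]1([O-])CCOCC1); water (O)
Why: Upjohn dihydroxylation; the cis-disubstituted C5=C6 is the least hindered of the three alkenes (the other two each carry a methyl), and syn addition from the diene face turned away from the C8–C1 bridge should set C5 and C6 as in the target.

**Step 7**
Reactants: 10 5,6-cis-diol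
Product: 11 5,6-acetonide of 10
Conditions: 2,2-dimethoxypropane, PPTS (cat.), CH2Cl2, rt
Reagents that add atoms: 2,2-dimethoxypropane (COC(C)(C)OC)
Why: Acid-catalysed transketalisation of a cis-1,2-diol to the dioxolane, which also pulls any C5–O/C11 hemiketal back to the ketone.

**Step 8**
Reactants: 11 5,6-acetonide
Product: 12 9,10-cis-diol of 11 (9-epi; both hydroxyls on the face turned away from C11)
Conditions: OsO4 (cat.), NMO, acetone–H2O, rt
Reagents that add atoms: N-methylmorpholine N-oxide (C[N+]1([O-])CCOCC1); water (O)
Why: Upjohn dihydroxylation; C3=C4 is now shielded on its open face by the neighbouring acetonide, so osmylation should go to C9=C10 from the face turned away from the C11 carbonyl, setting the tertiary C10 carbinol as in the target and C9 as its epimer.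

**Step 9**
Reactants: 12 9,10-cis-diol
Product: 13 9-ketone (10-hydroxy-9-oxo compound)
Conditions: Dess–Martin periodinane, CH2Cl2, 0 °C to rt
Reagents that add atoms: none
Why: Dess–Martin oxidation of the only secondary alcohol; the tertiary C10 hydroxyl, the silyl ether and the acetonide are inert.

**Step 10**
Reactants: 13 9-ketone
Product: 14 9,10-trans-diol (C9 as in the target)
Conditions: Me4NBH(OAc)3, MeCN–AcOH, −20 °C
Reagents that add atoms: none
Why: Hydroxyl-directed (Saksena–Evans) reduction; the borohydride exchanges onto the C10 hydroxyl and delivers hydride to C9 from that same, exposed face, so the new hydroxyl ends trans to C10–OH, and the C11 ketone, having no neighbouring hydroxyl, is left alone.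

**Step 11**
Reactants: 14 9,10-trans-diol
Product: 15 C11 methyl carbinol of 14 (racemic)
Conditions: CeCl3, CH3Li (excess), THF, −78 °C
Reagents that add atoms: methyllithium ([Li]C)
Why: Organocerium 1,2-addition; the weakly basic CH3CeCl2 should add to the β,γ-unsaturated bridging ketone without enolisation, from the face turned away from the oxygenated C8–C1 bridge, and the new C11 centre is lost again in step 14.

**Step 12**
Reactants: 15 C11 methyl carbinol (racemic)
Product: 16 9-acetate of 15 (single enantiomer, 9R)
Conditions: Candida antarctica lipase B (immobilised), vinyl acetate, MTBE, 40 °C, to about half conversion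
Reagents that add atoms: vinyl acetate (C=COC(C)=O)
Why: Lipase-catalysed kinetic resolution by irreversible transesterification; only the secondary C9 hydroxyl can react, the empirical size rule for lipases (large quaternary C10 against the C8 methylene) predicts the 9R alcohol to be acylated, and the unreacted enantiomer of 15 is removed by chromatography, so the step installs the C9 acetate and the absolute configuration together.

**Step 13**
Reactants: 16 9-acetate
Product: 17 C1 alcohol of 16
Conditions: HF·pyridine, pyridine, THF, 0 °C to rt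
Reagents that add atoms: none
Why: Fluoride desilylation under buffered acidic conditions, which should spare the acetate (no acyl migration) and the acetonide.

**Step 14**
Reactants: 17 C1 alcohol
Product: 19 ring-opened ten-membered diketone (C1 ketone; C7 acetyl; C2 now CH2), via bicyclic beta-hydroxy ketone 18 (not isolated)
Conditions: Dess–Martin periodinane, CH2Cl2, 0 °C; then DBU, 0 °C
Reagents that add atoms: none
Why: Dess–Martin oxidation of the only secondary alcohol, then retro-aldol fragmentation: the C11 alkoxide expels the C1 enolate because the C2–C11 bond overlaps with the C1 carbonyl and cleavage releases the bridged bicycle; C-protonation at C2 gives the β,γ-unsaturated ketone, and C7 keeps its configuration because it is not deprotonated in the brief, cold base treatment.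

**Step 15**
Reactants: 19 ring-opened diketone
Product: 20 C1 alcohol (C1 as in the target)
Conditions: Me4NBH(OAc)3, MeCN–AcOH, −20 °C
Reagents that add atoms: none
Why: Hydroxyl-directed (Saksena–Evans) reduction of the α-hydroxy ketone; hydride comes from boron held on the C10 hydroxyl, so C1–OH ends trans to C10–OH, while the methyl ketone, which has only an acetal and an ester oxygen nearby, is not reduced.

**Step 16**
Reactants: 20 C1 alcohol
Product: 21 isopropenyl compound
Conditions: Ph3PCH3Br, KOC(CH3)3, THF, 0 °C
Reagents that add atoms: methyltriphenylphosphonium bromide ([Br-].C[P+](c1ccccc1)(c1ccccc1)c1ccccc1)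
Why: Wittig methylenation of the unhindered methyl ketone; the ylide is not basic enough to deprotonate the free hydroxyls and should react faster with the ketone than it enolises C7 or attacks the acetate.

**Step 17**
Reactants: 21 isopropenyl compound; 22 angelic acid
Product: 23 C1 angelate
Conditions: 22, 2,4,6-Cl3C6H2COCl, Et3N, toluene, rt; then 21, DMAP, 60 °C
Reagents that add atoms: none
Why: Yamaguchi esterification, the standard way to acylate a hindered secondary alcohol with angelic acid without Z to E isomerisation; the tertiary C10 hydroxyl does not react.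

**Step 18**
Reactants: 23 C1 angelate
Product: 24 5,6-diol
Conditions: AcOH–H2O (4:1), 40 °C
Reagents that add atoms: none
Why: Mild acid hydrolysis of the acetonide; the esters, the isopropenyl group and the tertiary alcohol should survive.

**Step 19**
Reactants: 24 5,6-diol
Product: 25 3,4-epoxide (epoxy diol)
Conditions: VO(acac)2 (cat.), t-BuOOH, CH2Cl2, 0 °C
Reagents that add atoms: tert-butyl hydroperoxide (CC(C)(C)OO)
Why: Vanadium-catalysed hydroxyl-directed epoxidation; the allylic C5 hydroxyl delivers the oxygen to C3=C4 on its own face, which sets C3 and C4, while the isopropenyl group (only homoallylic to C6–OH) and the two enoates react far more slowly.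

**Step 20**
Reactants: 25 3,4-epoxide; 26 3-methylbut-2-enoyl chloride
Product: 27 C6 senecioate
Conditions: pyridine, DMAP (cat.), CH2Cl2, −20 °C
Reagents that add atoms: none
Why: Selective acylation; C6–OH should react before C5–OH, which is now flanked by the quaternary epoxide carbon, and pyridine instead of a stronger amine avoids deconjugation of the acyl chloride.

**Step 21**
Reactants: 27 C6 senecioate
Product: 28 CNP0416509.1
Conditions: Ac2O, pyridine, DMAP, CH2Cl2, rt
Reagents that add atoms: acetic anhydride (CC(=O)OC(C)=O)
Why: Acetylation of the remaining secondary hydroxyl at C5; the tertiary C10 hydroxyl is too hindered to react under these conditions.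

**Compound list**

1 | 4-methylanisole | COc1ccc(C)cc1 | starting material
2 | 1-methoxy-4-methylcyclohexa-1,4-diene | COC1=CCC(C)=CC1 | intermediate
3 | bromoform | BrC(Br)Br | starting material
4 | 7,7-dibromo-1-methoxy-4-methylbicyclo[4.1.0]hept-3-ene (racemic, cis-fused) | COC12CC=C(C)CC1C2(Br)Br | intermediate
5 | 2-bromo-5-methylcyclohepta-2,5-dien-1-one (not isolated) | O=C1CC=C(C)CC=C1Br | intermediate
6 | 4-methyltropone | CC1=CC=CC(=O)C=C1 | intermediate
7 | (E)-2-methylbut-2-enal | C/C=C(\C)C=O | starting material
8 | (E)-1-(tert-butyldimethylsilyloxy)-2-methylbuta-1,3-diene | C=C/C(C)=C/O[Si](C)(C)C(C)(C)C | intermediate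
9 | racemic exo [6+4] adduct: C11 ketone bridging C2 and C7; C1 OTBS; C3=C4(CH3)–C5=C6; C9=C10(CH3) | O=C1[C@@H]2/C=C\C(C)=C/[C@H]1[C@H](O[Si](C)(C)C(C)(C)C)/C(C)=C\C2 | intermediate
10 | 5,6-cis-diol of 9 (racemic) | O=C1[C@@H]2[C@H](O)[C@H](O)/C(C)=C\[C@H]1[C@H](O[Si](C)(C)C(C)(C)C)/C(C)=C\C2 | intermediate
11 | 5,6-acetonide (racemic) | O=C1[C@@H]2[C@H](O3)[C@H](OC3(C)C)/C(C)=C\[C@H]1[C@H](O[Si](C)(C)C(C)(C)C)/C(C)=C\C2 | intermediate
12 | 9,10-cis-diol, 9-epi (racemic) | O=C1[C@@H]2[C@H](O3)[C@H](OC3(C)C)/C(C)=C\[C@H]1[C@H](O[Si](C)(C)C(C)(C)C)[C@@](C)(O)[C@@H](O)C2 | intermediate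
13 | 10-hydroxy-9-ketone (racemic) | O=C1[C@@H]2[C@H](O3)[C@H](OC3(C)C)/C(C)=C\[C@H]1[C@H](O[Si](C)(C)C(C)(C)C)[C@@](C)(O)C(=O)C2 | intermediate
14 | 9,10-trans-diol (racemic) | O=C1[C@@H]2[C@H](O3)[C@H](OC3(C)C)/C(C)=C\[C@H]1[C@H](O[Si](C)(C)C(C)(C)C)[C@@](C)(O)[C@H](O)C2 | intermediate
15 | C11 methyl carbinol (racemic) | C[C@]1(O)[C@@H]2[C@H](O3)[C@H](OC3(C)C)/C(C)=C\[C@H]1[C@H](O[Si](C)(C)C(C)(C)C)[C@@](C)(O)[C@H](O)C2 | intermediate
16 | 9-acetate (single enantiomer) | C[C@]1(O)[C@@H]2[C@H](O3)[C@H](OC3(C)C)/C(C)=C\[C@H]1[C@H](O[Si](C)(C)C(C)(C)C)[C@@](C)(O)[C@H](OC(C)=O)C2 | intermediate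
17 | C1 alcohol | C[C@]1(O)[C@@H]2[C@H](O3)[C@H](OC3(C)C)/C(C)=C\[C@H]1[C@H](O)[C@@](C)(O)[C@H](OC(C)=O)C2 | intermediate
18 | bicyclic β-hydroxy ketone (C1 ketone, C11 carbinol; not isolated) | C[C@]1(O)[C@@H]2[C@H](O3)[C@H](OC3(C)C)/C(C)=C\[C@H]1C(=O)[C@@](C)(O)[C@H](OC(C)=O)C2 | intermediate
19 | ten-membered diketone: C1 ketone, 7-acetyl, (3Z)-alkene, 5,6-acetonide, 9-OAc, 10-OH | CC(=O)[C@H]1C[C@@H](OC(C)=O)[C@](C)(O)C(=O)C/C=C(C)\[C@@H](O2)[C@H]1OC2(C)C | intermediate
20 | C1 alcohol (1,10-trans-diol) | CC(=O)[C@H]1C[C@@H](OC(C)=O)[C@](C)(O)[C@@H](O)C/C=C(C)\[C@@H](O2)[C@H]1OC2(C)C | intermediate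
21 | 7-isopropenyl compound | C=C(C)[C@H]1C[C@@H](OC(C)=O)[C@](C)(O)[C@@H](O)C/C=C(C)\[C@@H](O2)[C@H]1OC2(C)C | intermediate
22 | angelic acid, (Z)-2-methylbut-2-enoic acid | C/C=C(/C)C(=O)O | starting material
23 | C1 angelate | C=C(C)[C@H]1C[C@@H](OC(C)=O)[C@](C)(O)[C@@H](OC(=O)/C(C)=C\C)C/C=C(C)\[C@@H](O2)[C@H]1OC2(C)C | intermediate
24 | 5,6-diol | C=C(C)[C@H]1C[C@@H](OC(C)=O)[C@](C)(O)[C@@H](OC(=O)/C(C)=C\C)C/C=C(C)\[C@@H](O)[C@H]1O | intermediate
25 | 3,4-epoxy-5,6-diol | C=C(C)[C@H]1C[C@@H](OC(C)=O)[C@](C)(O)[C@@H](OC(=O)/C(C)=C\C)C[C@H]2O[C@@]2(C)[C@@H](O)[C@H]1O | intermediate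
26 | 3-methylbut-2-enoyl chloride | CC(C)=CC(=O)Cl | starting material
27 | C6 senecioate, C5 alcohol | C=C(C)[C@H]1C[C@@H](OC(C)=O)[C@](C)(O)[C@@H](OC(=O)/C(C)=C\C)C[C@H]2O[C@@]2(C)[C@@H](O)[C@H]1OC(=O)C=C(C)C | intermediate
28 | CNP0416509.1 | C=C(C)[C@H]1C[C@@H](OC(C)=O)[C@](C)(O)[C@@H](OC(=O)/C(C)=C\C)C[C@H]2O[C@@]2(C)[C@@H](OC(C)=O)[C@H]1OC(=O)C=C(C)C | target

**Totals**

Total step count: 21. Longest linear sequence: 20 steps (steps 1 to 3 and 5 to 21, from 4-methylanisole).

**Steps most likely to fail**

Step 5. The tropone may add in the other orientation, since its ring methyl is too remote to steer, so that much of the material ends as the C5-methyl regioisomer. The fallback gives the tropone a removable bromine on the carbon that is to become C7. It sets out from 4: silver-assisted ring opening without the amine gives 5 as an isolated compound, and dehydrogenation with DDQ in dioxane gives 2-bromo-5-methyltropone F1. Cycloaddition of F1 with 8 should then be steered by size, the silyloxy-bearing diene terminus avoiding the brominated carbon, to give the 7-bromo adduct F2. Radical reduction with Bu3SnH and AIBN removes the bridgehead bromine with forced retention and comes back to the route at 9.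

Step 6. Osmylation may go to a trisubstituted alkene (C3=C4 or C9=C10) instead of C5=C6, giving poor site selectivity. The fallback masks the two electron-rich alkenes first and sets out from 9. mCPBA (two equivalents) should epoxidise both trisubstituted alkenes from their exposed faces to give the bis-epoxide F3. The only alkene left, C5=C6, is then dihydroxylated with OsO4 and NMO to the bis-epoxy diol F4, which is protected with 2,2-dimethoxypropane as the bis-epoxy acetonide F5. Both epoxides are deoxygenated with PPh3 and catalytic CH3ReO3 in toluene, which comes back to the route at 11.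

Step 8. If the C8–C1 bridge folds away from the ketone, the other face of C9=C10 is exposed and the tertiary C10 carbinol would form with the wrong configuration. The fallback uses that same face with anti instead of syn addition and sets out from 11. mCPBA should give the 9,10-epoxide F6 with its oxygen on the face that the target needs at C9. Dilute aqueous HClO4 in THF at 0 °C, stopped when the epoxide is consumed so that the acetonide survives, opens it at the tertiary C10 with inversion. This gives the trans-diol directly and comes back to the route at 14, bypassing 12 and 13.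

**Further compounds**

F1 | step 5 | 2-bromo-5-methyltropone | O=C1C(Br)=CC=C(C)C=C1
F2 | step 5 | 7-bromo exo [6+4] adduct (racemic) | O=C1[C@]2(Br)/C=C\C(C)=C/[C@H]1[C@H](O[Si](C)(C)C(C)(C)C)/C(C)=C\C2
F3 | step 6 | 3,4:9,10-bis-epoxide of 9 (racemic) | O=C1[C@@H]2/C=C\[C@]3(C)O[C@@H]3[C@H]1[C@H](O[Si](C)(C)C(C)(C)C)[C@@]4(C)O[C@H]4C2
F4 | step 6 | bis-epoxy 5,6-cis-diol (racemic) | O=C1[C@@H]2[C@H](O)[C@H](O)[C@]3(C)O[C@@H]3[C@H]1[C@H](O[Si](C)(C)C(C)(C)C)[C@@]4(C)O[C@H]4C2
F5 | step 6 | bis-epoxy 5,6-acetonide (racemic) | O=C1[C@@H]2[C@H](O5)[C@H](OC5(C)C)[C@]3(C)O[C@@H]3[C@H]1[C@H](O[Si](C)(C)C(C)(C)C)[C@@]4(C)O[C@H]4C2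
F6 | step 8 | 9,10-epoxide of 11 with oxygen on the C11 side (racemic) | O=C1[C@@H]2[C@H](O3)[C@H](OC3(C)C)/C(C)=C\[C@H]1[C@H](O[Si](C)(C)C(C)(C)C)[C@]4(C)O[C@@H]4C2
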